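The γ-pyranone is disconnected at the O1–C8a bond. The C4a=C8a double bond, shared by the pyranone and the carbocyclic tetrol ring, is carried into the precursor as the alkene of a cyclohexenyl ketone whose β-carbon is C8a. In one operation the key step joins the enol oxygen of a 1,3-diketone to C8a under aerobic palladium catalysis and regenerates C4a=C8a, which closes the pyranone without touching the carbinol centres C5 to C8. The precursor is a 1,3-diketone on a cyclohexene bearing a 5,6-cis acetonide and 7,8-trans benzyl ethers; its four stereocentres come from an enzymatic arene cis-dihydrodiol, an anti epoxidation and an allylic epoxide opening.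

Key step: step 12

Remark on numbering: carbocyclic intermediates carry chromone locants (C4a = alkene carbon bearing Br, Li or the acyl group; C8a = alkene CH; then C8, C7, C6, C5). With the ring drawn C4a→C5→C6→C7→C8→C8a clockwise, α is the lower face (that of the C5 and C6 oxygens) and β the upper face; the absolute configuration is that of the target, (5S,6S,7R,8S).
Remark on tautomers: diketone 15 is drawn in the diketo form and is assumed to exist and react mainly as its enol.

Step 1
Reactants: 1 1-bromo-4-iodobenzene
Product: 2 (1S,2R)-3-bromo-6-iodocyclohexa-3,5-diene-1,2-diol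
Conditions: E. coli JM109(pDTG601) whole cells (toluene dioxygenase), glucose, phosphate buffer pH 7.2, air, 30 °C
Reagents that add atoms: dioxygen, O=O
Why: Enzymatic arene cis-dihydroxylation by toluene dioxygenase should add both oxygens of O2 to one face of a 2,3-bond, with the larger iodine taking the place of the directing substituent, so that the enzyme sets both carbinol centres (later C5 and C6) in the sense opposite to that obtained from bromobenzene once iodine is removed.

Step 2
Reactants: 2 (1S,2R)-3-bromo-6-iodocyclohexa-3,5-diene-1,2-diol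
Product: 3 (1R,2R)-3-bromocyclohexa-3,5-diene-1,2-diol
Conditions: Bu3SnH (1.1 equiv), Pd(PPh3)4 (3 mol%), THF, 0 °C → rt; recrystallisation
Reagents that add atoms: none
Why: Palladium-catalysed hydrodehalogenation, in which zerovalent palladium inserts into the alkenyl C–I bond far faster than into C–Br and the tin hydride delivers hydrogen, should remove only iodine without touching the stereocentres, and crystallisation of 3 is the point at which any antipode arising from bromine-steered oxygenation can be purged.

Step 3
Reactants: 3 (1R,2R)-3-bromocyclohexa-3,5-diene-1,2-diol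
Product: 4 (3aR,7aR)-4-bromo-2,2-dimethyl-3a,7a-dihydro-1,3-benzodioxole
Conditions: Me2C(OMe)2, TsOH·H2O (cat.), acetone, 0 °C → rt; used at once
Reagents that add atoms: 2,2-dimethoxypropane, COC(C)(C)OC
Why: Acid-catalysed transacetalisation of the cis-1,2-diol should give the five-membered acetonide fast enough to outrun dehydration to the phenol, with no change at the stereocentres.

Step 4
Reactants: 4 (3aR,7aR)-4-bromo-2,2-dimethyl-3a,7a-dihydro-1,3-benzodioxole
Product: 5 4a-bromo-7β,8β-epoxy-5α,6α-(isopropylidenedioxy)cyclohex-4a(8a)-ene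
Conditions: mCPBA, NaHCO3, CH2Cl2, 0 °C → rt
Reagents that add atoms: 3-chloroperoxybenzoic acid (mCPBA), OOC(=O)c1cccc(Cl)c1
Why: Prilezhaev epoxidation should occur at the C7=C8 alkene, which is more electron-rich than the brominated C4a=C8a alkene, and from the β face because the cis-acetonide shields the α face, which sets the C7 oxygen.

Step 5
Reactants: 5 4a-bromo-7β,8β-epoxy-5α,6α-(isopropylidenedioxy)cyclohex-4a(8a)-ene; 6 benzyl alcohol
Product: 7 8α-benzyloxy-4a-bromo-5α,6α-(isopropylidenedioxy)cyclohex-4a(8a)-en-7β-ol
Conditions: BnOH (3 equiv), BF3·OEt2 (10 mol%), CH2Cl2, −30 → 0 °C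
Reagents that add atoms: none
Why: Acid-catalysed epoxide opening should take place at the allylic carbon C8 with inversion, since allylic stabilisation of the developing positive charge and the Fürst–Plattner trans-diaxial rule point the same way, which sets C8–OBn α and leaves C7–OH β (7,8-trans and 6,7-trans).

Step 6
Reactants: 7 8α-benzyloxy-4a-bromo-5α,6α-(isopropylidenedioxy)cyclohex-4a(8a)-en-7β-ol
Product: 8 7β,8α-bis(benzyloxy)-4a-bromo-5α,6α-(isopropylidenedioxy)cyclohex-4a(8a)-ene
Conditions: NaH, BnBr, Bu4NI (cat.), THF–DMF, 0 °C → rt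
Reagents that add atoms: benzyl bromide, BrCc1ccccc1
Why: Williamson ether synthesis on the C7 alkoxide should proceed without affecting any stereocentre, since the alkenyl bromide cannot eliminate within the ring and the acetonide is stable to base.

Step 7
Reactants: 8 7β,8α-bis(benzyloxy)-4a-bromo-5α,6α-(isopropylidenedioxy)cyclohex-4a(8a)-ene
Product: 10 1-[7β,8α-bis(benzyloxy)-5α,6α-(isopropylidenedioxy)cyclohex-4a(8a)-en-4a-yl]ethanone, via alkenyllithium 9 (not isolated)
Conditions: t-BuLi (2.1 equiv), Et2O, −78 °C; then MeC(O)N(OMe)Me, −78 → 0 °C; H2O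
Reagents that add atoms: N-methoxy-N-methylacetamide, CC(=O)N(C)OC; tert-butyllithium, [Li]C(C)(C)C (supplies the lithium of 9 only)
Why: Bromine–lithium exchange followed by the Weinreb ketone synthesis should give the methyl ketone, because the alkenyllithium cannot expel the C5 oxygen (that would need a cyclic allene) and the chelated tetrahedral adduct prevents a second addition.

Step 8
Reactants: 11 isovanillin (3-hydroxy-4-methoxybenzaldehyde)
Product: 12 3-(benzyloxy)-4-methoxybenzaldehyde
Conditions: BnBr, K2CO3, DMF, rt
Reagents that add atoms: benzyl bromide, BrCc1ccccc1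
Why: Williamson ether synthesis on the phenoxide, the only acidic site, should protect the phenol as the benzyl ether that is later removed together with the other two.

Step 9
Reactants: 12 3-(benzyloxy)-4-methoxybenzaldehyde
Product: 13 3-[3-(benzyloxy)-4-methoxyphenyl]propanoic acid
Conditions: Meldrum's acid, HCO2H–Et3N (5:2), 95 °C; then aq. HCl
Reagents that add atoms: 2,2-dimethyl-1,3-dioxane-4,6-dione (Meldrum's acid), CC1(C)OC(=O)CC(=O)O1
Why: A one-pot Knoevenagel condensation, conjugate reduction of the arylidene by formate, hydrolysis and decarboxylation should give the saturated acid directly, and the benzyl ether survives because no hydrogenation metal is present.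

Step 10
Reactants: 13 3-[3-(benzyloxy)-4-methoxyphenyl]propanoic acid
Product: 14 1-{3-[3-(benzyloxy)-4-methoxyphenyl]propanoyl}-1H-benzotriazole
Conditions: 1H-benzotriazole, DCC, CH2Cl2, 0 °C → rt
Reagents that add atoms: 1H-benzotriazole, c1ccc2[nH]nnc2c1
Why: Carbodiimide-mediated condensation should give the N-acylbenzotriazole, a neutral and isolable acyl donor suited to C-acylation of ketones.

Step 11
Reactants: 10 1-[7β,8α-bis(benzyloxy)-5α,6α-(isopropylidenedioxy)cyclohex-4a(8a)-en-4a-yl]ethanone; 14 1-{3-[3-(benzyloxy)-4-methoxyphenyl]propanoyl}-1H-benzotriazole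
Product: 15 5-[3-(benzyloxy)-4-methoxyphenyl]-1-[7β,8α-bis(benzyloxy)-5α,6α-(isopropylidenedioxy)cyclohex-4a(8a)-en-4a-yl]pentane-1,3-dione
Conditions: MgBr2·OEt2 (2.5 equiv), i-Pr2NEt (3 equiv), CH2Cl2, rt; then aq. citric acid
Reagents that add atoms: none
Why: Crossed Claisen condensation by soft enolisation should acylate the methyl group on carbon, because the magnesium-bound ketone is deprotonated by the amine only at CH3, the product is held as its magnesium diketonate against a second acylation, and the absence of strong base avoids γ-deprotonation at C8 and loss of the C7 benzyloxy group.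

Step 12
Reactants: 15 5-[3-(benzyloxy)-4-methoxyphenyl]-1-[7β,8α-bis(benzyloxy)-5α,6α-(isopropylidenedioxy)cyclohex-4a(8a)-en-4a-yl]pentane-1,3-dione
Product: 16 (5S,6S,7R,8S)-7,8-bis(benzyloxy)-2-{2-[3-(benzyloxy)-4-methoxyphenyl]ethyl}-5,6-(isopropylidenedioxy)-5,6,7,8-tetrahydro-4H-chromen-4-one
Conditions: Pd(OCOCF3)2 (10 mol%), 5-nitro-1,10-phenanthroline (12 mol%), O2 (1 atm), DMSO, 70 °C
Reagents that add atoms: none
Why: Proposed new method: the enol oxygen on C2 of the enolised diketone should add to C8a, the β-carbon of the cyclohexenyl ketone, while divalent palladium activates the C4a=C8a alkene (anti-oxypalladation, or oxa-Michael addition followed by formation of the palladium enolate), so that palladium comes to sit on C4a, and syn β-hydride loss of H8a then restores C4a=C8a inside the new γ-pyranone while O2 returns zerovalent palladium to the divalent state. The closest known reaction type is the oxidative cyclisation of 2'-hydroxychalcones to flavones by divalent palladium under oxygen, together with the aerobic palladium dehydrogenation of chromanones to chromones. The one ring formed (O1, C2, C3, C4, C4a, C8a) closes in the 6-endo-trig mode, and no stereocentre is created, because C4a and C8a end trigonal and C5 to C8 are not involved. The step needs O-attack at C8a and not at C4a, which the enone polarity secures since C8a is the electrophilic β-carbon, and carbon attack by C3 is excluded because it would close a three- or four-membered ring. It also needs hydride loss from C8a and not from C5, and no loss of the C5 oxygen: H8a lies syn to palladium as a consequence of the anti addition and its loss completes the cyclic push–pull system of the pyranone, whereas the C5 oxygen is held in a cis-fused acetal and, like the benzyl ethers, is a poor leaving group from palladium. The phenanthroline ligand is there to keep palladium from being locked up as a bis(diketonate) chelate of the substrate.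

Step 13
Reactants: 16 (5S,6S,7R,8S)-7,8-bis(benzyloxy)-2-{2-[3-(benzyloxy)-4-methoxyphenyl]ethyl}-5,6-(isopropylidenedioxy)-5,6,7,8-tetrahydro-4H-chromen-4-one
Product: 17 (5S,6S,7R,8S)-7,8-bis(benzyloxy)-2-{2-[3-(benzyloxy)-4-methoxyphenyl]ethyl}-5,6-dihydroxy-5,6,7,8-tetrahydro-4H-chromen-4-one
Conditions: AcOH–H2O (4:1), 50 °C
Reagents that add atoms: none
Why: Acid-catalysed acetal hydrolysis should cleave only the bonds to the isopropylidene carbon, so C5 and C6 keep their configuration, and the benzyl ethers and the pyranone are stable to dilute acid.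

Step 14
Reactants: 17 (5S,6S,7R,8S)-7,8-bis(benzyloxy)-2-{2-[3-(benzyloxy)-4-methoxyphenyl]ethyl}-5,6-dihydroxy-5,6,7,8-tetrahydro-4H-chromen-4-one
Product: 18 (5S,6S,7R,8S)-5,6,7,8-tetrahydroxy-2-[2-(3-hydroxy-4-methoxyphenyl)ethyl]-5,6,7,8-tetrahydro-4H-chromen-4-one
Conditions: H2 (1 atm), Pd/C (10%), MeOH–EtOAc, rt
Reagents that add atoms: none
Why: Catalytic hydrogenolysis should cleave the three PhCH2–O bonds under neutral conditions, while the vinylogous-ester C2=C3 bond and the tetrasubstituted C4a=C8a bond of the γ-pyranone are poor substrates for hydrogenation at 1 atm, so the target should be obtained after filtration.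

Compound list
1 | 1-bromo-4-iodobenzene | Brc1ccc(I)cc1 | starting material
2 | (1S,2R)-3-bromo-6-iodocyclohexa-3,5-diene-1,2-diol | O[C@@H]1C(I)=CC=C(Br)[C@@H]1O | intermediate
3 | (1R,2R)-3-bromocyclohexa-3,5-diene-1,2-diol | O[C@@H]1C=CC=C(Br)[C@@H]1O | intermediate
4 | (3aR,7aR)-4-bromo-2,2-dimethyl-3a,7a-dihydro-1,3-benzodioxole | CC1(C)O[C@@H]2C=CC=C(Br)[C@@H]2O1 | intermediate
5 | 4a-bromo-7β,8β-epoxy-5α,6α-(isopropylidenedioxy)cyclohex-4a(8a)-ene (epoxide anti to the acetonide) | CC1(C)O[C@@H]2[C@H]3O[C@H]3C=C(Br)[C@@H]2O1 | intermediate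
6 | benzyl alcohol | OCc1ccccc1 | starting material
7 | 8α-benzyloxy-4a-bromo-5α,6α-(isopropylidenedioxy)cyclohex-4a(8a)-en-7β-ol | CC1(C)O[C@@H]2[C@@H](O)[C@H](OCc3ccccc3)C=C(Br)[C@@H]2O1 | intermediate
8 | 7β,8α-bis(benzyloxy)-4a-bromo-5α,6α-(isopropylidenedioxy)cyclohex-4a(8a)-ene | CC1(C)O[C@@H]2[C@@H](OCc3ccccc3)[C@H](OCc3ccccc3)C=C(Br)[C@@H]2O1 | intermediate
9 | 7β,8α-bis(benzyloxy)-5α,6α-(isopropylidenedioxy)cyclohex-4a(8a)-en-4a-yllithium | [Li]C1=C[C@@H](OCc2ccccc2)[C@H](OCc2ccccc2)[C@H]2OC(C)(C)O[C@@H]12 | intermediate
10 | 1-[7β,8α-bis(benzyloxy)-5α,6α-(isopropylidenedioxy)cyclohex-4a(8a)-en-4a-yl]ethanone | CC(=O)C1=C[C@@H](OCc2ccccc2)[C@H](OCc2ccccc2)[C@H]2OC(C)(C)O[C@@H]12 | intermediate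
11 | isovanillin (3-hydroxy-4-methoxybenzaldehyde) | COc1ccc(C=O)cc1O | starting material
12 | 3-(benzyloxy)-4-methoxybenzaldehyde | COc1ccc(C=O)cc1OCc1ccccc1 | intermediate
13 | 3-[3-(benzyloxy)-4-methoxyphenyl]propanoic acid | COc1ccc(CCC(=O)O)cc1OCc1ccccc1 | intermediate
14 | 1-{3-[3-(benzyloxy)-4-methoxyphenyl]propanoyl}-1H-benzotriazole | COc1ccc(CCC(=O)n2nnc3ccccc32)cc1OCc1ccccc1 | intermediate
15 | 5-[3-(benzyloxy)-4-methoxyphenyl]-1-[7β,8α-bis(benzyloxy)-5α,6α-(isopropylidenedioxy)cyclohex-4a(8a)-en-4a-yl]pentane-1,3-dione | COc1ccc(CCC(=O)CC(=O)C2=C[C@@H](OCc3ccccc3)[C@H](OCc3ccccc3)[C@H]3OC(C)(C)O[C@@H]23)cc1OCc1ccccc1 | intermediate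
16 | (5S,6S,7R,8S)-7,8-bis(benzyloxy)-2-{2-[3-(benzyloxy)-4-methoxyphenyl]ethyl}-5,6-(isopropylidenedioxy)-5,6,7,8-tetrahydro-4H-chromen-4-one | COc1ccc(CCc2cc(=O)c3c(o2)[C@@H](OCc2ccccc2)[C@H](OCc2ccccc2)[C@H]2OC(C)(C)O[C@@H]32)cc1OCc1ccccc1 | intermediate
17 | (5S,6S,7R,8S)-7,8-bis(benzyloxy)-2-{2-[3-(benzyloxy)-4-methoxyphenyl]ethyl}-5,6-dihydroxy-5,6,7,8-tetrahydro-4H-chromen-4-one | COc1ccc(CCc2cc(=O)c3c(o2)[C@@H](OCc2ccccc2)[C@H](OCc2ccccc2)[C@@H](O)[C@H]3O)cc1OCc1ccccc1 | intermediate
18 | (5S,6S,7R,8S)-5,6,7,8-tetrahydroxy-2-[2-(3-hydroxy-4-methoxyphenyl)ethyl]-5,6,7,8-tetrahydro-4H-chromen-4-one | COc1ccc(CCc2cc(=O)c3c(o2)[C@@H](O)[C@H](O)[C@@H](O)[C@H]3O)cc1O | target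

Total step count: 14. Longest linear sequence: 11 steps (steps 1 to 7 and 11 to 14).

Steps most likely to fail

Step 12 (new method). What may go wrong: β-hydride loss towards C5 in place of C8a, giving a cross-conjugated dienone and destroying the C5 centre; sequestration of palladium by the diketonate so that turnover stops; or stalling at the non-oxidised oxa-Michael stage. Fallback, setting out from 15 and coming back at 16: the ring closure and the oxidation are separated and the oxidant is changed from palladium to a hydride acceptor. Diketone 15 is cyclised under acid catalysis (camphorsulfonic acid, CH2Cl2, rt) in the 6-endo oxa-Michael sense, the ring–chain isomerisation known for enone-bearing 1,3-diketones and for 2'-hydroxychalcones, to the 4a,8a-dihydropyranone F1. F1 is then dehydrogenated with DDQ (dioxane, TsOH cat., 60 °C), the standard conversion of flavanones and dihydropyranones into 4-pyranones. In this oxidation hydride leaves the dienol from C8a, the carbon next to O1, because only that loss leads to an aromatic 4-hydroxypyrylium ion; the regiochemical question of the palladium step therefore does not arise. If the oxa-Michael equilibrium lies on the side of 15, both operations are run in one flask so that the oxidation drains it.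

Step 11. What may go wrong: incomplete soft enolisation of the hindered, chelating methyl ketone, competing O-acylation, or conjugate addition of the liberated benzotriazole to the enone. Fallback, setting out from 10 and 13 and coming back at 15: the carbon–carbon bond is made by an aldol addition at the alcohol oxidation level and the diketone is reached by oxidation. Acid 13 is reduced with BH3·THF to 3-[3-(benzyloxy)-4-methoxyphenyl]propan-1-ol F2, which is oxidised with Dess–Martin periodinane to 3-[3-(benzyloxy)-4-methoxyphenyl]propanal F3. The kinetic lithium enolate of 10 (LiN(SiMe3)2, THF, −78 °C) is added to F3 to give the β-hydroxy ketone F4 as a mixture of carbinol epimers, and Dess–Martin oxidation of F4 gives 15.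

Step 14. What may go wrong: over-reduction of the pyranone C2=C3 bond, or hydrogenolytic cleavage of the allylic C8–O or C5–O bond before the two alkyl benzyl ethers are gone. Fallback, setting out from 17 and coming back at 18: the benzyl ethers are removed by Lewis-acid dealkylation in place of reduction, with BCl3 and pentamethylbenzene as cation scavenger (CH2Cl2, −78 °C, methanol quench). This cleaves aryl and alkyl benzyl ethers, leaves the aryl methyl ether and all C=C bonds untouched, and makes no new compound (F0).

Further compounds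
F1 | step 12 | 7,8-bis(benzyloxy)-2-{2-[3-(benzyloxy)-4-methoxyphenyl]ethyl}-5,6-(isopropylidenedioxy)-4a,5,6,7,8,8a-hexahydro-4H-chromen-4-one (C5 to C8 as in 16, C4a and C8a unassigned) | COc1ccc(CCC2=CC(=O)C3C(O2)[C@@H](OCc2ccccc2)[C@H](OCc2ccccc2)[C@H]2OC(C)(C)O[C@@H]32)cc1OCc1ccccc1
F2 | step 11 | 3-[3-(benzyloxy)-4-methoxyphenyl]propan-1-ol | COc1ccc(CCCO)cc1OCc1ccccc1
F3 | step 11 | 3-[3-(benzyloxy)-4-methoxyphenyl]propanal | COc1ccc(CCC=O)cc1OCc1ccccc1
F4 | step 11 | 5-[3-(benzyloxy)-4-methoxyphenyl]-1-[7β,8α-bis(benzyloxy)-5α,6α-(isopropylidenedioxy)cyclohex-4a(8a)-en-4a-yl]-3-hydroxypentan-1-one (carbinol epimers) | COc1ccc(CCC(O)CC(=O)C2=C[C@@H](OCc3ccccc3)[C@H](OCc3ccccc3)[C@H]3OC(C)(C)O[C@@H]23)cc1OCc1ccccc1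
F0 | step 14 | none | none
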